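**Retrosynthetic overview**
- The γ-pyrone (C ring) is opened at O1–C2. This gives a 2-aryl-3-amino-1-(2,4,6-trihydroxyaryl)propenone, which closes with loss of NH3.
- Key disconnection: the C3–C1' bond and the neighbouring 2'-OH come from one N–O-tethered [3,3] shift of an N-aryloxy enaminone. In this shift the B-ring phenol is dearomatised for a moment.
- That enaminone is made from an A-ring dimethylamino-enaminone and an O-(chromen-7-yl)hydroxylamine. No protecting groups are used.
- A part: phloroacetophenone is mono-C-prenylated (its two ring CH are equivalent), then a C1 unit is added. B part: resorcinol and prenal give the chromenol, which is O-aminated.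
- Ring order: the dimethylpyran on the B part forms first (step 1) and the γ-pyrone C ring forms last (step 5). Both benzene rings are bought.

Assumption: the target has no stereocentre and no E/Z-defined alkene, so it is achiral and needs no enantiocontrol. The two stereocentres of intermediate 11 are transient.

**Step 1**
Reactants: 1 resorcinol; 2 3-methylbut-2-enal (prenal)
Product: 4 2,2-dimethyl-2H-chromen-7-ol, via 3-hydroxy-6-(3-methylbut-2-en-1-ylidene)cyclohexa-2,4-dien-1-one (vinylogous o-quinone methide) 3 (not isolated)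
Conditions: pyridine, 140 °C (sealed tube), 16 h; 1 in 2-fold excess
Reagents that add atoms: none
Why: Formal [3+3] chromenylation, in which aldol-type attack of resorcinol C4 (less hindered than C2) on prenal, loss of water to 3 and oxa-6π electrocyclisation give mainly the 7-hydroxy isomer, with no stereocentre formed.

**Step 2**
Reactants: 4 2,2-dimethyl-2H-chromen-7-ol
Product: 5 O-(2,2-dimethyl-2H-chromen-7-yl)hydroxylamine
Conditions: KOtBu (1.05 equiv), DMF, 0 °C; then H2N–O–C6H3-2,4-(NO2)2 (1.1 equiv), 0 °C → rt; used at once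
Reagents that add atoms: O-(2,4-dinitrophenyl)hydroxylamine, NOc1ccc(cc1[N+](=O)[O-])[N+](=O)[O-]
Why: Electrophilic amination (SN2 at nitrogen), in which the potassium phenoxide displaces 2,4-dinitrophenoxide, is the established access to oxygenated phenoxyamines and leaves the chromene alkene untouched.

**Step 3**
Reactants: 6 2,4,6-trihydroxyacetophenone (phloroacetophenone); 7 1-bromo-3-methylbut-2-ene (prenyl bromide)
Product: 8 1-[2,4,6-trihydroxy-3-(3-methylbut-2-en-1-yl)phenyl]ethan-1-one
Conditions: KOH (1.1 equiv), H2O, 0 °C → rt; 7 (0.9 equiv)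
Reagents that add atoms: none
Why: C-alkylation of an acylphloroglucinol anion in water (through its cyclohexadienone tautomer) is known chemistry, and because the two ring CH are equivalent only one mono-C-prenyl isomer can form, while limiting 7 curbs bis-alkylation.

**Step 4**
Reactants: 8 1-[2,4,6-trihydroxy-3-(3-methylbut-2-en-1-yl)phenyl]ethan-1-one
Product: 9 (E)-3-(dimethylamino)-1-[2,4,6-trihydroxy-3-(3-methylbut-2-en-1-yl)phenyl]prop-2-en-1-one
Conditions: t-BuOCH(NMe2)2 (3 equiv), THF, 65 °C
Reagents that add atoms: tert-butoxybis(dimethylamino)methane (Bredereck's reagent), CC(C)(C)OC(N(C)C)N(C)C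
Why: Aminomethylenation of a methyl ketone (enaminone synthesis) works on hydroxyacetophenones, and Bredereck's reagent is chosen because, unlike DMF dimethyl acetal, it cannot O-methylate the acidic phenols.

**Step 5**
Reactants: 5 O-(2,2-dimethyl-2H-chromen-7-yl)hydroxylamine; 9 (E)-3-(dimethylamino)-1-[2,4,6-trihydroxy-3-(3-methylbut-2-en-1-yl)phenyl]prop-2-en-1-one
Product: 13 Krausianone 2, 5,7-dihydroxy-3-(7-hydroxy-2,2-dimethyl-2H-chromen-6-yl)-6-(3-methylbut-2-en-1-yl)-4H-chromen-4-one, via (Z)-3-{[(2,2-dimethyl-2H-chromen-7-yl)oxy]amino}-1-[2,4,6-trihydroxy-3-(3-methylbut-2-en-1-yl)phenyl]prop-2-en-1-one 10 (not isolated), via 2-(2,2-dimethyl-7-oxo-6,7-dihydro-2H-chromen-6-yl)-3-imino-1-[2,4,6-trihydroxy-3-(3-methylbut-2-en-1-yl)phenyl]propan-1-one 11 (not isolated), via 3-amino-2-(7-hydroxy-2,2-dimethyl-2H-chromen-6-yl)-1-[2,4,6-trihydroxy-3-(3-methylbut-2-en-1-yl)phenyl]prop-2-en-1-one 12 (not isolated)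
Conditions: 5 (1.2 equiv), AcOH (2 equiv), EtOH, rt, 2 h; then 78 °C, 8 h (Ar, dark)
Reagents that add atoms: none
Why: Proposed new method: AcOH-promoted amine exchange converts 9 into the N-aryloxy enaminone 10 (tautomer of the O-aryl aldoxime of the β-keto aldehyde), whose C=C–N–O–C=C array and weak N–O bond allow a [3,3]-sigmatropic shift (the oxygen analogue of the Fischer indolisation, known for O-arylhydroxylamines with ketones and 1,3-dicarbonyls on the way to 3-acylbenzofurans) onto the less hindered ortho carbon C6 (para to the pyran oxygen), which breaks the aromaticity of the chromenol ring in dienone-imine 11 (its two transient stereocentres are erased), then tautomerises to 12 with the new C3–C1' bond next to a free 2'-OH, after which 12 closes like any 2-hydroxyaryl enaminone (6-endo addition–elimination, loss of NH3) through the unhindered ring OH next to C–H rather than the OH buttressed by the prenyl group (as 3'-prenyl-2',4',6'-trihydroxychalcones favour 6-prenylflavanones) to give the 6-prenyl isomer, while any 3-aroylbenzofuran from 5-ring closure can re-enter through the known ring-opening/recyclisation of 3-(2-hydroxyaroyl)benzofurans to 2'-hydroxyisoflavones.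

**Compound list**
1 | resorcinol | Oc1cccc(O)c1 | starting material
2 | 3-methylbut-2-enal (prenal) | CC(C)=CC=O | starting material
3 | 3-hydroxy-6-(3-methylbut-2-en-1-ylidene)cyclohexa-2,4-dien-1-one (not isolated) | O=C1C=C(O)C=CC1=CC=C(C)C | intermediate
4 | 2,2-dimethyl-2H-chromen-7-ol | CC1(C)C=Cc2ccc(O)cc2O1 | intermediate
5 | O-(2,2-dimethyl-2H-chromen-7-yl)hydroxylamine | CC1(C)C=Cc2ccc(ON)cc2O1 | intermediate
6 | 2,4,6-trihydroxyacetophenone | CC(=O)c1c(O)cc(O)cc1O | starting material
7 | 1-bromo-3-methylbut-2-ene (prenyl bromide) | CC(C)=CCBr | starting material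
8 | 1-[2,4,6-trihydroxy-3-(3-methylbut-2-en-1-yl)phenyl]ethan-1-one | CC(=O)c1c(O)cc(O)c(CC=C(C)C)c1O | intermediate
9 | (E)-3-(dimethylamino)-1-[2,4,6-trihydroxy-3-(3-methylbut-2-en-1-yl)phenyl]prop-2-en-1-one | CN(C)/C=C/C(=O)c1c(O)cc(O)c(CC=C(C)C)c1O | intermediate
10 | (Z)-3-{[(2,2-dimethyl-2H-chromen-7-yl)oxy]amino}-1-[2,4,6-trihydroxy-3-(3-methylbut-2-en-1-yl)phenyl]prop-2-en-1-one (not isolated) | CC(C)=CCc1c(O)cc(O)c(C(=O)/C=C\NOc2ccc3C=CC(C)(C)Oc3c2)c1O | intermediate
11 | 2-(2,2-dimethyl-7-oxo-6,7-dihydro-2H-chromen-6-yl)-3-imino-1-[2,4,6-trihydroxy-3-(3-methylbut-2-en-1-yl)phenyl]propan-1-one (dearomatised dienone, diastereomer mixture, not isolated) | CC(C)=CCc1c(O)cc(O)c(C(=O)C(C=N)C2C=C3C=CC(C)(C)OC3=CC2=O)c1O | intermediate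
12 | 3-amino-2-(7-hydroxy-2,2-dimethyl-2H-chromen-6-yl)-1-[2,4,6-trihydroxy-3-(3-methylbut-2-en-1-yl)phenyl]prop-2-en-1-one (not isolated) | CC(C)=CCc1c(O)cc(O)c(C(=O)C(=CN)c2cc3C=CC(C)(C)Oc3cc2O)c1O | intermediate
13 | Krausianone 2 | CC(C)=CCc1c(O)cc2occ(-c3cc4c(cc3O)OC(C)(C)C=C4)c(=O)c2c1O | target

**Step count:** 5 steps in total. The longest linear sequence is 3 steps (1 → 4 → 5 → 13, or 6 → 8 → 9 → 13).

**Steps most likely to fail**

**Step 5 (highest risk).**
- The weakly nucleophilic 5 may exchange slowly with 9.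
- 10 may collapse to 5,7-dihydroxy-6-prenylchromone and 5.
- The aldoxime tautomer of 10 may lose chromenol to give a β-keto nitrile.
- The shift may partly go to C8 of the chromenol.
- The final closure may give some 8-prenyl isomer.

The fallback replaces the sigmatropic union by a cross-coupling. It sets out from 4 and 9 and comes back at 13. Compound 4 is iodinated ortho to the OH (I2, NaHCO3, THF–H2O, 0 °C) to 6-iodo-2,2-dimethyl-2H-chromen-7-ol F1. Miyaura borylation (B2pin2, Pd(dppf)Cl2, KOAc, dioxane, 80 °C) then gives 2,2-dimethyl-6-(4,4,5,5-tetramethyl-1,3,2-dioxaborolan-2-yl)-2H-chromen-7-ol F2. In parallel 9 is closed with exactly one equivalent of I2 (MeOH, 0 °C) to 5,7-dihydroxy-3-iodo-6-(3-methylbut-2-en-1-yl)-4H-chromen-4-one F3. Suzuki–Miyaura coupling of F2 with F3 (Pd(PPh3)4, aq. Na2CO3, DME, 70 °C) gives 13.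

**Step 2.** The phenoxide may attack the dinitroarene (SNAr) instead of nitrogen, and 5 may not survive isolation. The fallback builds the Ar–O–N unit by C–O coupling instead of amination. It sets out from 4 and comes back at 5.
- 4 is converted (Tf2O, pyridine, CH2Cl2, 0 °C) into 2,2-dimethyl-2H-chromen-7-yl trifluoromethanesulfonate F4.
- F4 is borylated (B2(OH)4, XPhos-Pd-G2, KOAc, EtOH, 80 °C) to (2,2-dimethyl-2H-chromen-7-yl)boronic acid F5.
- F5 is coupled with N-hydroxyphthalimide under Chan–Lam conditions (Cu(OAc)2, pyridine, 4 Å MS, air, DCE, rt) to 2-[(2,2-dimethyl-2H-chromen-7-yl)oxy]isoindoline-1,3-dione F6.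
- F6 is cleaved with N2H4·H2O (CHCl3–MeOH, rt) to 5.

**Step 4.** The formamidinium electrophile may attack the free ring carbon C5 of 8, or 9 may close early to the chromone. The fallback uses enolate formylation instead of an amide acetal. It sets out from 8 and comes back at 10. Compound 8 is treated with NaH (5 equiv) and ethyl formate (THF, 0 °C → rt, buffered quench). This gives (Z)-3-hydroxy-1-[2,4,6-trihydroxy-3-(3-methylbut-2-en-1-yl)phenyl]prop-2-en-1-one F7, which is in ring–chain equilibrium with its 2-hydroxychromanone. F7 condenses directly with 5 (AcOH, EtOH, rt) to 10 and then follows step 5.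

**Further compounds**
F1 | step 5 | 6-iodo-2,2-dimethyl-2H-chromen-7-ol | CC1(C)C=Cc2cc(I)c(O)cc2O1
F2 | step 5 | 2,2-dimethyl-6-(4,4,5,5-tetramethyl-1,3,2-dioxaborolan-2-yl)-2H-chromen-7-ol | CC1(C)C=Cc2cc(B3OC(C)(C)C(C)(C)O3)c(O)cc2O1
F3 | step 5 | 5,7-dihydroxy-3-iodo-6-(3-methylbut-2-en-1-yl)-4H-chromen-4-one | CC(C)=CCc1c(O)cc2occ(I)c(=O)c2c1O
F4 | step 2 | 2,2-dimethyl-2H-chromen-7-yl trifluoromethanesulfonate | CC1(C)C=Cc2ccc(OS(=O)(=O)C(F)(F)F)cc2O1
F5 | step 2 | (2,2-dimethyl-2H-chromen-7-yl)boronic acid | CC1(C)C=Cc2ccc(B(O)O)cc2O1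
F6 | step 2 | 2-[(2,2-dimethyl-2H-chromen-7-yl)oxy]isoindoline-1,3-dione | CC1(C)C=Cc2ccc(ON3C(=O)c4ccccc4C3=O)cc2O1
F7 | step 4 | (Z)-3-hydroxy-1-[2,4,6-trihydroxy-3-(3-methylbut-2-en-1-yl)phenyl]prop-2-en-1-one | CC(C)=CCc1c(O)cc(O)c(C(=O)/C=C\O)c1O
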